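**Plan**

1. The target is isocupressic acid 15-oleate, a labda-8(17),13E-dien-19-oic acid (ring A = C1–C5, C10; ring B = C5–C10; side chain C11–C16 on C9; C17 on C8; C19 on C4; C20 on C10). The retrosynthesis cuts the C15–O ester bond and the C19 oxidation level, then C13=C14 (olefination of a C13 methyl ketone), then C9–C10 and C4–C5 together in one oxidative radical bicyclization, then C1–C2 (dianion alkylation).
2. Enabling feature: C4 bears the C19 carboxyl, so a temporary C3 ketone makes C4 the α-carbon of a β-keto ester that Mn(OAc)3 oxidises to an electrophilic radical. The trisubstituted 5(10)- and 8(9)-alkenes of an (E)-geranylacetone chain lie 1,5 to each other, and the 8(17)-methylene is what oxidative termination of the C8 radical by Cu(OAc)2 leaves behind.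
3. Forward order: chain assembly (allylic oxidation, bromide, γ-alkylation); ring A, then ring B by the C9–C10 bond, in one cascade; side-chain olefination; removal of the C3 oxygen; reductive removal of the auxiliary; C15 acylation; reoxidation of C19.
4. Stereochemistry: C4, C5, C9 and C10 are set relative to each other by the chair–chair transition state of the E,E-diene (axial C19 ester, trans fusion, equatorial C11). The absolute sense comes from the (1R,2S,5R)-8-phenylmenthyl ester, 13E from the olefination, and 9Z arrives with oleoyl chloride.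
5. Helpers and their removal: dioxolane (step 5), C3 ketone (steps 8–10), auxiliary (step 11).

Key step: step 6

Assumption: the auxiliary acts through its usual stacked conformation (phenyl over one face of the acyl π-system, ester carbonyl syn to the C3 ketone carbon), so the (1R,2S,5R) ester should lead to the (4R,5R,9S,10R) series; if the sense were opposite, the enantiomeric auxiliary would be used with no other change.

**Route**

Step 1
Reactants: 1 (E)-geranylacetone (isomerically pure, free of nerylacetone)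
Product: 2 2-[(3E)-4,8-dimethylnona-3,7-dien-1-yl]-2-methyl-1,3-dioxolane
Conditions: ethylene glycol, PPTS (cat.), benzene, reflux, azeotropic removal of water
Reagents that add atoms: ethylene glycol, OCCO
Why: Acid-catalysed ketalisation masks the future C13 ketone against the dianion of step 5, and PPTS is too weak an acid to protonate the trisubstituted alkenes.

Step 2
Reactants: 2 2-[(3E)-4,8-dimethylnona-3,7-dien-1-yl]-2-methyl-1,3-dioxolane
Product: 3 (2E,6E)-2,6-dimethyl-9-(2-methyl-1,3-dioxolan-2-yl)nona-2,6-dien-1-ol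
Conditions: SeO2 (cat.), t-BuOOH (5.5 M in decane), CH2Cl2, 0 °C to rt
Reagents that add atoms: selenium dioxide, O=[Se]=O (oxygen donor, regenerated by tert-butyl hydroperoxide, CC(C)(C)OO)
Why: Allylic oxidation by ene reaction and [2,3]-sigmatropic shift should be selective for the E-methyl of the terminal, least hindered isopropylidene group and give the E-allylic alcohol whose CH2OH carbon becomes C1.

Step 3
Reactants: 3 (2E,6E)-2,6-dimethyl-9-(2-methyl-1,3-dioxolan-2-yl)nona-2,6-dien-1-ol
Product: 4 2-[(3E,7E)-9-bromo-4,8-dimethylnona-3,7-dien-1-yl]-2-methyl-1,3-dioxolane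
Conditions: PPh3, CBr4, CH2Cl2, −20 to 0 °C
Reagents that add atoms: carbon tetrabromide, BrC(Br)(Br)Br
Why: The Appel reaction converts the primary allylic alcohol into the bromide under neutral conditions, without allylic transposition and without harm to the dioxolane.

Step 4
Reactants: 5 ethyl 2-methyl-3-oxobutanoate, 6 (1R,2S,5R)-8-phenylmenthol
Product: 7 (1R,2S,5R)-8-phenylmenthyl 2-methyl-3-oxobutanoate (both C2 epimers)
Conditions: DMAP (cat.), toluene, reflux, ethanol distilled off
Reagents that add atoms: none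
Why: DMAP-catalysed transesterification of an enolisable β-keto ester proceeds through the acylketene and accepts hindered secondary alcohols; the carbinol centre of the auxiliary is untouched and the C2 centre is unimportant.

Step 5
Reactants: 7 (1R,2S,5R)-8-phenylmenthyl 2-methyl-3-oxobutanoate, 4 2-[(3E,7E)-9-bromo-4,8-dimethylnona-3,7-dien-1-yl]-2-methyl-1,3-dioxolane
Product: 9 (1R,2S,5R)-8-phenylmenthyl (6E,10E)-2,6,10-trimethyl-3,14-dioxopentadeca-6,10-dienoate, via ketal-protected alkylation product 8 (not isolated)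
Conditions: NaH, THF, 0 °C; n-BuLi, 0 °C; 4, 0 °C to rt; then 1 M HCl, THF/H2O, rt
Reagents that add atoms: water, O
Why: The acetoacetate dianion is alkylated at its more basic γ-carbon by the primary allylic bromide in an SN2 reaction that keeps the E geometry (forming C1–C2), and the acidic work-up frees the methyl ketone; the C2 epimers converge in step 6.

Step 6
Reactants: 9 (1R,2S,5R)-8-phenylmenthyl (6E,10E)-2,6,10-trimethyl-3,14-dioxopentadeca-6,10-dienoate
Product: 10 (1R,2S,5R)-8-phenylmenthyl (4R,5R,9S,10R)-3,13-dioxo-14,15-dinorlabd-8(17)-en-19-oate (trans-decalin; 3-ketone; axial 4β-ester and 4α-methyl; 10β-methyl; 8(17)-methylene; equatorial 3-oxobutyl chain on C9)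
Conditions: Mn(OAc)3·2H2O (2.2 equiv), Cu(OAc)2·H2O (1 equiv), degassed AcOH, 25–40 °C, argon
Reagents that add atoms: none
Why: The Mn(OAc)3 enolate of the β-keto ester loses divalent manganese to give the planar, electrophilic C4 radical, which adds 6-endo-trig to C5 of the 5(10)-alkene (ring A; endo because the C3 ketone lies inside the forming ring); the resulting tertiary C10 radical adds 6-endo-trig to C9 of the 8(9)-alkene, which forms the C9–C10 bond and closes ring B, and Cu(OAc)2 captures the tertiary C8 radical as an alkylcopper species of trivalent copper that loses a β-hydrogen from the least hindered position (C17) to give the 8(17)-methylene. The closest known reaction type is the Mn(OAc)3/Cu(OAc)2 oxidative free-radical polyene cyclization of 2-methyl-3-oxo esters, including its 8-phenylmenthyl ester version. The relative configuration at C4, C5, C10 and C9 should follow from a chair–chair transition state of the E,E-diene: the ketone oxygen sits syn to the C4 methyl so the ester becomes axial (4β, the C19 position), the ring fusion is trans (H5 anti to C20), and C11 on C9 is equatorial because it is trans to C7 on the alkene. The absolute configuration should come from the auxiliary, whose phenyl ring stacks over one face of the C4 radical so that C5 bonds to the open face. The step needs 6-endo over 5-exo closure (secured by the ring ketone and the trisubstituted alkenes), oxidation of the C8 radical before any further cyclization (secured by a side chain that ends in a ketone and carries no third alkene) and exocyclic over endocyclic elimination (the copper-mediated pathway favours the least substituted alkene).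

Step 7
Reactants: 10 (1R,2S,5R)-8-phenylmenthyl (4R,5R,9S,10R)-3,13-dioxo-14,15-dinorlabd-8(17)-en-19-oate, 11 triethyl phosphonoacetate
Product: 12 15-ethyl 19-[(1R,2S,5R)-8-phenylmenthyl] (4R,5R,9S,10R,13E)-3-oxolabda-8(17),13-diene-15,19-dioate
Conditions: NaH, THF, 0 to 50 °C
Reagents that add atoms: none
Why: The Horner–Wadsworth–Emmons olefination should take place only at the unhindered C13 methyl ketone (the C3 ketone is flanked by the quaternary C4) and should favour the 13E enoate; the minor 13Z isomer is removed by chromatography.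

Step 8
Reactants: 12 15-ethyl 19-[(1R,2S,5R)-8-phenylmenthyl] (4R,5R,9S,10R,13E)-3-oxolabda-8(17),13-diene-15,19-dioate
Product: 13 15-ethyl 19-[(1R,2S,5R)-8-phenylmenthyl] (3S,4R,5R,9S,10R,13E)-3-hydroxylabda-8(17),13-diene-15,19-dioate (3β-alcohol)
Conditions: NaBH4, MeOH/THF, 0 °C
Reagents that add atoms: none
Why: NaBH4 reduces only the ketone (enoate and hindered ester are inert), and hydride delivery from the α face, away from the axial C19 ester and C20 methyl, should give mainly the equatorial 3β-alcohol, a centre that is erased in step 10.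

Step 9
Reactants: 13 15-ethyl 19-[(1R,2S,5R)-8-phenylmenthyl] (3S,4R,5R,9S,10R,13E)-3-hydroxylabda-8(17),13-diene-15,19-dioate
Product: 14 15-ethyl 19-[(1R,2S,5R)-8-phenylmenthyl] (3S,4R,5R,9S,10R,13E)-3-[(imidazol-1-yl)carbonothioyloxy]labda-8(17),13-diene-15,19-dioate
Conditions: 1,1'-thiocarbonyldiimidazole, DMAP (cat.), ClCH2CH2Cl, reflux
Reagents that add atoms: 1,1'-thiocarbonyldiimidazole, S=C(n1ccnc1)n1ccnc1
Why: Thioacylation under non-basic conditions activates the hindered secondary alcohol for radical deoxygenation and avoids the alkoxide that could open the β-hydroxy ester by retro-aldol cleavage.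

Step 10
Reactants: 14 15-ethyl 19-[(1R,2S,5R)-8-phenylmenthyl] (3S,4R,5R,9S,10R,13E)-3-[(imidazol-1-yl)carbonothioyloxy]labda-8(17),13-diene-15,19-dioate
Product: 15 15-ethyl 19-[(1R,2S,5R)-8-phenylmenthyl] (4S,5R,9S,10R,13E)-labda-8(17),13-diene-15,19-dioate
Conditions: Bu3SnH, AIBN (cat.), toluene, 110 °C
Reagents that add atoms: none
Why: In this Barton–McCombie deoxygenation the secondary C3 radical is reduced by Bu3SnH much faster than it could attack the remote alkenes, which leaves the C3 methylene and removes the helper oxygen.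

Step 11
Reactants: 15 15-ethyl 19-[(1R,2S,5R)-8-phenylmenthyl] (4S,5R,9S,10R,13E)-labda-8(17),13-diene-15,19-dioate
Product: 16 (4S,5R,9S,10R,13E)-labda-8(17),13-diene-15,19-diol
Conditions: LiAlH4, THF, 0 °C then reflux; aqueous work-up
Reagents that add atoms: none
Why: LiAlH4 reduces the enoate 1,2 at 0 °C to the E-allylic alcohol and, on heating, cleaves the hindered C19 ester reductively (the only practical way to remove this auxiliary), so 6 can be recovered.

Step 12
Reactants: 16 (4S,5R,9S,10R,13E)-labda-8(17),13-diene-15,19-diol, 17 oleoyl chloride [(9Z)-octadec-9-enoyl chloride]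
Product: 18 (4S,5R,9S,10R,13E)-19-hydroxylabda-8(17),13-dien-15-yl (9Z)-octadec-9-enoate
Conditions: 17 (1.05 equiv), pyridine, CH2Cl2, −40 to −20 °C
Reagents that add atoms: none
Why: Acylation should be kinetically selective for the unhindered primary allylic C15 alcohol over the neopentyl, axial C19 alcohol (1,3-diaxial to C20), and the 9Z alkene arrives unchanged with 17.

Step 13
Reactants: 18 (4S,5R,9S,10R,13E)-19-hydroxylabda-8(17),13-dien-15-yl (9Z)-octadec-9-enoate
Product: 19 (4S,5R,9S,10R,13E)-19-oxolabda-8(17),13-dien-15-yl (9Z)-octadec-9-enoate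
Conditions: Dess–Martin periodinane, CH2Cl2, 0 °C to rt
Reagents that add atoms: none
Why: Dess–Martin oxidation takes the only free alcohol to the non-enolisable C19 aldehyde without touching the three alkenes or the allylic ester.

Step 14
Reactants: 19 (4S,5R,9S,10R,13E)-19-oxolabda-8(17),13-dien-15-yl (9Z)-octadec-9-enoate
Product: 20 (4S,5R,9S,10R,13E)-15-[(9Z)-octadec-9-enoyloxy]labda-8(17),13-dien-19-oic acid (isocupressic acid 15-oleate)
Conditions: NaClO2, NaH2PO4, 2-methyl-2-butene (excess), t-BuOH/THF/H2O, 0 °C to rt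
Reagents that add atoms: sodium chlorite, [Na+].[O-]Cl=O
Why: Pinnick oxidation converts the hindered aldehyde into the acid under mildly acidic conditions that leave the oleate ester intact, while 2-methyl-2-butene scavenges the hypochlorous acid that would otherwise attack the alkenes.

**Compound list**

1 | (E)-geranylacetone, (5E)-6,10-dimethylundeca-5,9-dien-2-one | CC(=O)CC/C=C(\C)CCC=C(C)C | starting material
2 | 2-[(3E)-4,8-dimethylnona-3,7-dien-1-yl]-2-methyl-1,3-dioxolane | CC1(CC/C=C(\C)CCC=C(C)C)OCCO1 | intermediate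
3 | (2E,6E)-2,6-dimethyl-9-(2-methyl-1,3-dioxolan-2-yl)nona-2,6-dien-1-ol | CC1(CC/C=C(\C)CC/C=C(\C)CO)OCCO1 | intermediate
4 | 2-[(3E,7E)-9-bromo-4,8-dimethylnona-3,7-dien-1-yl]-2-methyl-1,3-dioxolane | CC1(CC/C=C(\C)CC/C=C(\C)CBr)OCCO1 | intermediate
5 | ethyl 2-methyl-3-oxobutanoate | CCOC(=O)C(C)C(C)=O | starting material
6 | (1R,2S,5R)-8-phenylmenthol, (1R,2S,5R)-5-methyl-2-(2-phenylpropan-2-yl)cyclohexan-1-ol | O[C@@H]1C[C@H](C)CC[C@H]1C(C)(C)c2ccccc2 | starting material
7 | (1R,2S,5R)-8-phenylmenthyl 2-methyl-3-oxobutanoate | CC(=O)C(C)C(=O)O[C@@H]1C[C@H](C)CC[C@H]1C(C)(C)c2ccccc2 | intermediate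
8 | (1R,2S,5R)-8-phenylmenthyl (6E,10E)-2,6,10-trimethyl-13-(2-methyl-1,3-dioxolan-2-yl)-3-oxotrideca-6,10-dienoate | CC1(CC/C=C(\C)CC/C=C(\C)CCC(=O)C(C)C(=O)O[C@@H]2C[C@H](C)CC[C@H]2C(C)(C)c3ccccc3)OCCO1 | intermediate
9 | (1R,2S,5R)-8-phenylmenthyl (6E,10E)-2,6,10-trimethyl-3,14-dioxopentadeca-6,10-dienoate | CC(=O)CC/C=C(\C)CC/C=C(\C)CCC(=O)C(C)C(=O)O[C@@H]1C[C@H](C)CC[C@H]1C(C)(C)c2ccccc2 | intermediate
10 | (1R,2S,5R)-8-phenylmenthyl (4R,5R,9S,10R)-3,13-dioxo-14,15-dinorlabd-8(17)-en-19-oate | C=C1CC[C@@H]2[C@](C)(CCC(=O)[C@]2(C)C(=O)O[C@@H]3C[C@H](C)CC[C@H]3C(C)(C)c4ccccc4)[C@H]1CCC(C)=O | intermediate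
11 | triethyl phosphonoacetate | CCOC(=O)CP(=O)(OCC)OCC | starting material
12 | 15-ethyl 19-[(1R,2S,5R)-8-phenylmenthyl] (4R,5R,9S,10R,13E)-3-oxolabda-8(17),13-diene-15,19-dioate | C=C1CC[C@@H]2[C@](C)(CCC(=O)[C@]2(C)C(=O)O[C@@H]3C[C@H](C)CC[C@H]3C(C)(C)c4ccccc4)[C@H]1CC/C(C)=C/C(=O)OCC | intermediate
13 | 15-ethyl 19-[(1R,2S,5R)-8-phenylmenthyl] (3S,4R,5R,9S,10R,13E)-3-hydroxylabda-8(17),13-diene-15,19-dioate | C=C1CC[C@@H]2[C@](C)(CC[C@H](O)[C@]2(C)C(=O)O[C@@H]3C[C@H](C)CC[C@H]3C(C)(C)c4ccccc4)[C@H]1CC/C(C)=C/C(=O)OCC | intermediate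
14 | 15-ethyl 19-[(1R,2S,5R)-8-phenylmenthyl] (3S,4R,5R,9S,10R,13E)-3-[(imidazol-1-yl)carbonothioyloxy]labda-8(17),13-diene-15,19-dioate | C=C1CC[C@@H]2[C@](C)(CC[C@H](OC(=S)n5ccnc5)[C@]2(C)C(=O)O[C@@H]3C[C@H](C)CC[C@H]3C(C)(C)c4ccccc4)[C@H]1CC/C(C)=C/C(=O)OCC | intermediate
15 | 15-ethyl 19-[(1R,2S,5R)-8-phenylmenthyl] (4S,5R,9S,10R,13E)-labda-8(17),13-diene-15,19-dioate | C=C1CC[C@@H]2[C@](C)(CCC[C@]2(C)C(=O)O[C@@H]3C[C@H](C)CC[C@H]3C(C)(C)c4ccccc4)[C@H]1CC/C(C)=C/C(=O)OCC | intermediate
16 | (4S,5R,9S,10R,13E)-labda-8(17),13-diene-15,19-diol | C=C1CC[C@@H]2[C@](C)(CCC[C@]2(C)CO)[C@H]1CC/C(C)=C/CO | intermediate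
17 | oleoyl chloride, (9Z)-octadec-9-enoyl chloride | CCCCCCCC/C=C\CCCCCCCC(=O)Cl | starting material
18 | (4S,5R,9S,10R,13E)-19-hydroxylabda-8(17),13-dien-15-yl (9Z)-octadec-9-enoate | C=C1CC[C@@H]2[C@](C)(CCC[C@]2(C)CO)[C@H]1CC/C(C)=C/COC(=O)CCCCCCC/C=C\CCCCCCCC | intermediate
19 | (4S,5R,9S,10R,13E)-19-oxolabda-8(17),13-dien-15-yl (9Z)-octadec-9-enoate | C=C1CC[C@@H]2[C@](C)(CCC[C@]2(C)C=O)[C@H]1CC/C(C)=C/COC(=O)CCCCCCC/C=C\CCCCCCCC | intermediate
20 | (4S,5R,9S,10R,13E)-15-[(9Z)-octadec-9-enoyloxy]labda-8(17),13-dien-19-oic acid | C=C1CC[C@@H]2[C@](C)(CCC[C@]2(C)C(=O)O)[C@H]1CC/C(C)=C/COC(=O)CCCCCCC/C=C\CCCCCCCC | target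

**Totals**

Total step count: 14. Longest linear sequence: 13 steps (1 → 2 → 3 → 4 → 9 → 10 → 12 → 13 → 14 → 15 → 16 → 18 → 19 → 20, i.e. steps 1–3 and 5–14); step 4 is the side branch.

**Steps most likely to fail, with fallbacks**

Step 6. What may go wrong is weak facial discrimination at the free, unchelated C4 radical, so that both trans-decalin series form, together with some loss of regiocontrol in the final elimination. The fallback moves the control to a Lewis-acid chelate and adds the C4 methyl afterwards; it sets out from bromide 4 and comes back at diol 16.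
- Because the chelate holds the ketone and ester carbonyls syn, the ester starts equatorial, and the link between the shielded face and the decalin series is the reverse of that in step 6. The enantiomeric auxiliary, (1S,2R,5S)-8-phenylmenthol F1, is therefore used.
- F1 is heated with 2,2,6-trimethyl-4H-1,3-dioxin-4-one (xylene, 140 °C) to give (1S,2R,5S)-8-phenylmenthyl 3-oxobutanoate F2.
- The dianion of F2 (NaH, then n-BuLi, THF, 0 °C) is alkylated with 4 to the ketal-protected 3-oxo ester F3, and 1 M HCl frees the 2-unsubstituted diketo ester F4.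
- Mn(OAc)3·2H2O and Cu(OAc)2·H2O with Yb(OTf)3 in CF3CH2OH at 0 °C should close both rings through the ytterbium-chelated radical, in which the auxiliary blocks one face of a rigid plane, to give the 4-demethyl bicyclic keto ester F5.
- K2CO3 and MeI in acetone should methylate C4 from the α face, anti to the axial C20 methyl, to give the 4α-methyl 4β-ester F6.
- Steps 7 to 10 applied to this ester series give the 13E enoate F7, the 3β-alcohol F8, the thiocarbonylimidazolide F9 and the deoxygenated diester F10; LiAlH4 reduction of F10 as in step 11 gives 16.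

Step 9. What may go wrong is slow or incomplete thioacylation of the C3 carbinol, which is flanked by the quaternary C4, with retro-aldol cleavage under forcing conditions. The fallback removes the oxygen at the ketone level; it sets out from ketone 12 and comes back at 15. Ketone 12 is condensed with p-toluenesulfonylhydrazide (EtOH, cat. AcOH, reflux) to the C3 tosylhydrazone F11. Reduction with catecholborane (CHCl3, 0 °C) and then NaOAc·3H2O at reflux should give the C3 methylene of 15 through the diazene, with loss of sulfinate and nitrogen and without affecting the enoate.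

Step 2. What may go wrong is over-oxidation to the enal, competing oxidation at the internal alkene and partial loss of the dioxolane. The fallback replaces the allylic C–H oxidation by terminal cleavage and a stabilised Wittig reaction; it sets out from 1 and comes back at 3.
- NBS in aqueous THF at 0 °C should give the terminal bromohydrin (5E)-9-bromo-10-hydroxy-6,10-dimethylundec-5-en-2-one F12.
- K2CO3 in MeOH closes it to the epoxide (5E)-9,10-epoxy-6,10-dimethylundec-5-en-2-one F13.
- H5IO6 in THF/Et2O cleaves the epoxide to (4E)-4-methyl-8-oxonon-4-enal F14.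
- Ph3P=C(CH3)CO2Et in CH2Cl2 reacts only at the aldehyde and should give the E-enoate ethyl (2E,6E)-2,6-dimethyl-10-oxoundeca-2,6-dienoate F15.
- Ethylene glycol with PPTS gives the ketal ethyl (2E,6E)-2,6-dimethyl-9-(2-methyl-1,3-dioxolan-2-yl)nona-2,6-dienoate F16.
- i-Bu2AlH in CH2Cl2 at −78 °C reduces F16 to 3.

**Further compounds**

F1 | step 6 | (1S,2R,5S)-8-phenylmenthol | O[C@H]1C[C@@H](C)CC[C@@H]1C(C)(C)c2ccccc2
F2 | step 6 | (1S,2R,5S)-8-phenylmenthyl 3-oxobutanoate | CC(=O)CC(=O)O[C@H]1C[C@@H](C)CC[C@@H]1C(C)(C)c2ccccc2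
F3 | step 6 | (1S,2R,5S)-8-phenylmenthyl (6E,10E)-6,10-dimethyl-13-(2-methyl-1,3-dioxolan-2-yl)-3-oxotrideca-6,10-dienoate | CC1(CC/C=C(\C)CC/C=C(\C)CCC(=O)CC(=O)O[C@H]2C[C@@H](C)CC[C@@H]2C(C)(C)c3ccccc3)OCCO1
F4 | step 6 | (1S,2R,5S)-8-phenylmenthyl (6E,10E)-6,10-dimethyl-3,14-dioxopentadeca-6,10-dienoate | CC(=O)CC/C=C(\C)CC/C=C(\C)CCC(=O)CC(=O)O[C@H]1C[C@@H](C)CC[C@@H]1C(C)(C)c2ccccc2
F5 | step 6 | (1S,2R,5S)-8-phenylmenthyl (4S,5R,9S,10R)-3,13-dioxo-14,15,18-trinorlabd-8(17)-en-19-oate | C=C1CC[C@@H]2[C@](C)(CCC(=O)[C@H]2C(=O)O[C@H]3C[C@@H](C)CC[C@@H]3C(C)(C)c4ccccc4)[C@H]1CCC(C)=O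
F6 | step 6 | (1S,2R,5S)-8-phenylmenthyl (4R,5R,9S,10R)-3,13-dioxo-14,15-dinorlabd-8(17)-en-19-oate | C=C1CC[C@@H]2[C@](C)(CCC(=O)[C@]2(C)C(=O)O[C@H]3C[C@@H](C)CC[C@@H]3C(C)(C)c4ccccc4)[C@H]1CCC(C)=O
F7 | step 6 | 15-ethyl 19-[(1S,2R,5S)-8-phenylmenthyl] (4R,5R,9S,10R,13E)-3-oxolabda-8(17),13-diene-15,19-dioate | C=C1CC[C@@H]2[C@](C)(CCC(=O)[C@]2(C)C(=O)O[C@H]3C[C@@H](C)CC[C@@H]3C(C)(C)c4ccccc4)[C@H]1CC/C(C)=C/C(=O)OCC
F8 | step 6 | 15-ethyl 19-[(1S,2R,5S)-8-phenylmenthyl] (3S,4R,5R,9S,10R,13E)-3-hydroxylabda-8(17),13-diene-15,19-dioate | C=C1CC[C@@H]2[C@](C)(CC[C@H](O)[C@]2(C)C(=O)O[C@H]3C[C@@H](C)CC[C@@H]3C(C)(C)c4ccccc4)[C@H]1CC/C(C)=C/C(=O)OCC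
F9 | step 6 | 15-ethyl 19-[(1S,2R,5S)-8-phenylmenthyl] (3S,4R,5R,9S,10R,13E)-3-[(imidazol-1-yl)carbonothioyloxy]labda-8(17),13-diene-15,19-dioate | C=C1CC[C@@H]2[C@](C)(CC[C@H](OC(=S)n5ccnc5)[C@]2(C)C(=O)O[C@H]3C[C@@H](C)CC[C@@H]3C(C)(C)c4ccccc4)[C@H]1CC/C(C)=C/C(=O)OCC
F10 | step 6 | 15-ethyl 19-[(1S,2R,5S)-8-phenylmenthyl] (4S,5R,9S,10R,13E)-labda-8(17),13-diene-15,19-dioate | C=C1CC[C@@H]2[C@](C)(CCC[C@]2(C)C(=O)O[C@H]3C[C@@H](C)CC[C@@H]3C(C)(C)c4ccccc4)[C@H]1CC/C(C)=C/C(=O)OCC
F11 | step 9 | 15-ethyl 19-[(1R,2S,5R)-8-phenylmenthyl] (4R,5R,9S,10R,13E)-3-(p-tolylsulfonylhydrazono)labda-8(17),13-diene-15,19-dioate | C=C1CC[C@@H]2[C@](C)(CCC(=NNS(=O)(=O)c5ccc(C)cc5)[C@]2(C)C(=O)O[C@@H]3C[C@H](C)CC[C@H]3C(C)(C)c4ccccc4)[C@H]1CC/C(C)=C/C(=O)OCC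
F12 | step 2 | (5E)-9-bromo-10-hydroxy-6,10-dimethylundec-5-en-2-one | CC(=O)CC/C=C(\C)CCC(Br)C(C)(C)O
F13 | step 2 | (5E)-9,10-epoxy-6,10-dimethylundec-5-en-2-one | CC(=O)CC/C=C(\C)CCC1OC1(C)C
F14 | step 2 | (4E)-4-methyl-8-oxonon-4-enal | CC(=O)CC/C=C(\C)CCC=O
F15 | step 2 | ethyl (2E,6E)-2,6-dimethyl-10-oxoundeca-2,6-dienoate | CC(=O)CC/C=C(\C)CC/C=C(\C)C(=O)OCC
F16 | step 2 | ethyl (2E,6E)-2,6-dimethyl-9-(2-methyl-1,3-dioxolan-2-yl)nona-2,6-dienoate | CC1(CC/C=C(\C)CC/C=C(\C)C(=O)OCC)OCCO1
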